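A closed, stirred vessel starts with solid E and dissolved Q. E dissolves to Z, Z takes up Q to give Z.Q, and Z takes up Z.Q to give Z.Z.Q, while Q pairs off to Q2 and Z.Q exchanges with L.

E 5.0 × 10⁻⁴ M; Q 0.900 mM; time 1.5 min

- the Z.Q standing at 1.5 min, as a percentage of the E charged
- the change that raises the amount of Z.Q at 1.5 min, in percent of the E charged most ("none" if none brings more than 2 percentage points) (grey / ochre / green / none)
- amount of Z.Q at 1.5 min, in percent of the E charged, after green

    Z + Z.Q → Z.Z.Q (k1 = 95 M⁻¹ s⁻¹)
    Z + Q → Z.Q (k2 = 46 M⁻¹ s⁻¹)
    2 Q → Q2 (k3 = 23 M⁻¹ s⁻¹)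
    Z.Q ⇌ L (K4 = 0.15, k4 = 0.0099 s⁻¹)
    E ⇌ Z, rate k5*(cs5 - [Z]) while solid is left; crystals form when [Z] > cs5 (cs5 = 0.31 mM, k5 = 0.10 s⁻¹)

What should be watched? Z.Q and Q together. Z makes Z.Q with Q at constant 46 M⁻¹ s⁻¹ and uses it up at constant 95 M⁻¹ s⁻¹, so [Z] cancels from the ratio of the two rates, and, counting these two steps and leaving out the exchange with L, Z.Q stops rising where [Z.Q] = S[Q], with S = 0.484, the selectivity factor.

And Q at the reading? Its pairing has a first half-life of 24.2 s and at the start takes Q faster than Z can at the solubility 0.31 mM. Counting pairing and nothing else leaves 0.190 mM. So the balance level B, the Z.Q at which making and use by Z are equal at the Q reckoned for the reading, is 0.0922 mM.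

Does Z.Q get there in time? With Z at 0.31 mM, its half-time of approach is 0.392 min, shorter than the 1.5 min of the run. The exchange with L relaxes in 0.152 min, also shorter.

Where is that weakest? Z also takes Q, which should put Q below my value, while Z below 0.31 mM should leave Z.Q lagging above B. These errors pull in opposite directions.

Your numbers? I commit to y = 18.4%. B contains neither dissolution setting, so I expect no gain from ochre or green, and the same y after green. Grey raises B to 0.103 mM, a gain of 2.2 percentage points against the mark of 2 points, so I pick grey.

The forecast gives 16%, grey and 15.5%, reasoning that “doubling Q favours Z.Q over Z.Z.Q by competing for Z”. It stands lower than my y.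

The simulation gives y = 16.9% and best = grey, with grey worth 6.4 points, ochre 1.5 points and green 3 points, so yb = 19.8%.

In this flask, Q reads 13% of its charge at 1.50 min against my 21.2%, and Z.Q is being made at 0.682 of the rate at which it is used up, each step taken net. The neighbour flask holds 2.0 × 10⁻⁴ M of E with the same Q. B contains no E, so the reckoning stays at 0.0922 mM, which is 46.1% of that smaller charge. That neighbour flask gives y = 38.8%, which is 0.0775 mM of Z.Q against 0.0844 mM in the first flask, with Z.Z.Q at 38.8% of the E charged, one Z.Z.Q counted as two.

(The numbers of this flask are invented, and the outcome is calculated.)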